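The data were generated by integration from invented constants, and the scatter is random.

The easy mistake with the autumn flask is to count its 4.5 mM of catalyst as working catalyst, although 7.1 mM of added ligand stands beside it, more than the catalyst. If the ligand binds tightly, nearly every catalyst sits in the idle complex, an off-cycle complex, and [catalyst] follows [idle complex]/[added ligand]. The number to reckon with is then the load, the catalyst charged divided by the ligand left over once each catalyst has taken one: 1.73. The rule to test is that the rate of product formation runs in proportion to the load.

| flask | substrate | gas phase | catalyst | added ligand | remark | time |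
|---|---|---|---|---|---|---|
| autumn | 0.50 M | 200 mM (held) | 4.5 mM | 7.1 mM | the very flask that is asked about, followed so far |  |
| midnight | 0.50 M | 200 mM (held) | 4.5 mM | 11 mM | run made earlier |  |
| flask | 0.50 M | 200 mM (held) | 4.5 mM | 7.1 mM |  | 12 min |

| autumn: time / min | autumn: product / % | midnight: time / min | midnight: product / % |
|---|---|---|---|
| 0.667 | 2.8 | 3.00 | 3.9 |
| 1.50 | 2.0 | 6.00 | 8.0 |
| 3.00 | 7.0 | 10.0 | 10.2 |
| 5.00 | 11.2 | 12.0 | 12.4 |

(standard deviation of a reading: 1 percentage point)

1. the product standing at 12 min, as a percentage of the substrate charged
2. the change that raises the amount of product at 12 min, in percent of the substrate charged most ("none" if none brings more than 2 percentage points) (teal / red / amber / none)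
3. amount of product at 12 min, in percent of the substrate charged, after teal

- teal: doubling the transfer coefficient of the gas phase, all else as stated
- red: doubling the amount of catalyst, all else as stated
- amber: doubling the saturation concentration of gas phase, all else as stated

- at the start none of the gas is dissolved
- what was read earlier has a scatter of 1 percentage point, one standard deviation
- candidate steps: gas phase <-> dissolved gas; substrate + dissolved gas + catalyst <-> catalyst + product; catalyst + added ligand <-> idle complex

The two columns differ in the ligand charge. The autumn run reaches 11.2% at 5.00 min, a slope of 0.0224 min⁻¹ as a fraction of the substrate. The midnight run reaches 12.4% at 12.0 min, a slope of 0.0103 min⁻¹. The midnight load is 0.692, so the loads stand in the ratio 2.50 and the slopes in the ratio 2.17. Each slope rests on one reading with a scatter of 1 percentage point, so the two ratios count as alike.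

The rate thus answers to the ligand, and my own reckoning expects little from teal. Its straight line gives 26.9% at 12 min, on the high side if the rate sags later. Red charges 9.00 mM, more than the ligand, so the load loses its meaning and free catalyst jumps; red is my choice.

The forecast gives 25%, red as best and 26.5% after teal, lower than my line, on the ground of “mild substrate depletion”.

The flask gives 22.0% and 22.0% after teal. Teal adds 0.022 points, amber 17 points and red 20 points, so red is best.

    gas phase ⇌ dissolved gas, rate k1*(csat - [dissolved gas]) (kL = 0.792 s⁻¹)
    substrate + dissolved gas + catalyst ⇌ catalyst + product (K = 3.57 M⁻¹, k = 7.08 M⁻² s⁻¹)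
    catalyst + added ligand ⇌ idle complex, settled at all times (K = 4700 M⁻¹)

The autumn flask has not come to rest at 12.0 min. Catalyst stands at 6.82% of its charge at 1.20 min and at 6.82% at 120 min, in keeping with a load that stays 1.73. Product still climbs to 41.6% at 120 min, a further 20 points. The quotient [product]/([substrate][dissolved gas]) is 1.41 M⁻¹ at 12.0 min and 3.57 M⁻¹ at 120 min, beside 3.57 M⁻¹.

In the neighbouring flask with 0.0018 M of catalyst, the load falls to 0.340, and the autumn slope scaled by it gives 5.28% at 12 min. The computed flask gives 6.43%.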